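**Retrosynthetic overview**
- Feature: with the ring numbered O1–O2–C3–C4–C5–C6 and the side chain C7–C8(Me)–C9…, the methyl-bearing carbons C4 and C8 have the same sense on either side of C6. C3–C9 is therefore a masked C2-symmetric (2S,6S)-2,6-dimethyl-4-oxoheptanedioate.
- Key disconnection: C4–CH3 and C8–CH3, both made in one operation by auxiliary-controlled enolate methylation at the two ends of the ketal-protected 4-oxoheptanedioyl bis-imide.
- The two hydroxyls of the derived C2 diol are homotopic, so either can be tosylated. C9–C10 comes from a copper-catalysed Grignard coupling, C3–C2' from a diazoacetate homologation, and the C3 carbinol from asymmetric hydrogenation.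
- The only ring (the 1,2-dioxane) is closed late: O2–C3 by 6-exo SN2 attack of a C6 hydroperoxy ketal on the C3 mesylate (inversion). C6–CH3 is the last C–C bond, by axial methyl delivery to the ring peroxycarbenium ion, followed by CH2OH → CO2H.

Key step: step 3

Assumption: the C6 epimers of 22 and 23 and the E/Z isomers of 20 and 21 are carried as mixtures, because all of them converge on the single cation 24.

**Step 1**
Reactants: 1 4-oxoheptanedioic acid; 2 (S)-4-benzyloxazolidin-2-one (2 equiv)
Product: 4 (4S,4'S)-3,3'-(4-oxoheptanedioyl)bis(4-benzyl-1,3-oxazolidin-2-one), via bis(pivalic) mixed anhydride 3 (not isolated)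
Conditions: PivCl, Et3N, THF, −20 °C; then LiCl, 2, −20 °C to rt
Reagents that add atoms: none
Why: One-pot mixed-anhydride N-acylation of the oxazolidinone (LiCl/Et3N) activates both carboxyl groups under conditions mild enough to leave the 4-ketone untouched.

**Step 2**
Reactants: 4
Product: 5 (4S,4'S)-3,3'-[3,3'-(1,3-dioxolane-2,2-diyl)dipropanoyl]bis(4-benzyl-1,3-oxazolidin-2-one) (the ethylene ketal of 4)
Conditions: TMSOCH2CH2OTMS, TMSOTf (cat.), CH2Cl2, −78 to −20 °C; pyridine quench
Reagents that add atoms: 1,2-bis(trimethylsilyloxy)ethane, C[Si](C)(C)OCCO[Si](C)(C)C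
Why: Noyori ketalisation converts the unhindered ketone into the dioxolane at low temperature without touching the imides, which masks the only other enolisable carbonyl before the enolate chemistry.

**Step 3**
Reactants: 5; 6 iodomethane (excess)
Product: 8 (4S,4'S)-3,3'-[(2S,2'S)-3,3'-(1,3-dioxolane-2,2-diyl)bis(2-methylpropanoyl)]bis(4-benzyl-1,3-oxazolidin-2-one), via bis(sodium enolate) 7 (not isolated)
Conditions: 5 added to NaN(SiMe3)2 (2.3 equiv), THF, −78 °C; then MeI (10 equiv), −78 °C
Reagents that add atoms: iodomethane (compound 6), CI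
Why: Adding 5 to excess NaN(SiMe3)2 deprotonates both imide α-CH2 groups to give two independent sodium-chelated (Z)-enolates (7), and each is methylated by iodomethane in an SN2 reaction; this forms the C2–CH3 and C6–CH3 bonds of the heptanedioyl chain (C4–CH3 and C8–CH3 of the target) and closes no ring. The closest known reaction is the Evans asymmetric alkylation of N-acyloxazolidinone sodium enolates, here run at both ends of a symmetric diacid. Each new stereocentre is set by its own auxiliary: chelation fixes the enolate, the C4 benzyl group shields one face and iodomethane enters anti to it, which for an (S)-auxiliary and a CH2R enolate substituent gives the (S) centre, and since both arms carry the same auxiliary the product is (2S,6S). The step needs face selectivity on both arms, C-alkylation only at the two imide α-carbons and no acyl transfer between the arms; the dioxolane removes the ketone α-protons, inverse addition to excess base keeps both arms enolised (an enolate is no acyl acceptor), and excess iodomethane at −78 °C should outrun a Dieckmann-type closure. The minor (2S,6R) and (2R,6R) isomers are diastereomers of 8 while the auxiliaries are attached, so they should be removable by chromatography or crystallisation before cleavage.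

**Step 4**
Reactants: 8
Product: 9 (2S,2'S)-3,3'-(1,3-dioxolane-2,2-diyl)bis(2-methylpropan-1-ol)
Conditions: LiBH4, MeOH (2 equiv), THF, 0 °C
Reagents that add atoms: none
Why: LiBH4 reduction of N-acyloxazolidinones cleaves the exocyclic acyl group to the primary alcohol without epimerising the α-methyl centres, leaves the ketal intact and releases the auxiliary for recovery.

**Step 5**
Reactants: 9
Product: 10 (2S)-3-{2-[(2S)-3-hydroxy-2-methylpropyl]-1,3-dioxolan-2-yl}-2-methylpropyl 4-methylbenzenesulfonate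
Conditions: TsCl (1.05 equiv), Ag2O, KI (cat.), CH2Cl2, 0 °C to rt
Reagents that add atoms: p-toluenesulfonyl chloride, Cc1ccc(cc1)S(=O)(=O)Cl
Why: Ag2O/KI-mediated monotosylation of symmetric diols stops after one sulfonylation, and since the two hydroxyls of C2-symmetric 9 are homotopic either one gives the same compound.

**Step 6**
Reactants: 10; 11 (7-bromoheptyl)benzene (3 equiv)
Product: 13 (2S)-2-methyl-3-{2-[(2R)-2-methyl-10-phenyldecyl]-1,3-dioxolan-2-yl}propan-1-ol, via 7-phenylheptylmagnesium bromide 12 (not isolated)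
Conditions: 11, Mg, THF, 40 °C; then 10, Li2CuCl4 (5 mol %), THF, −78 °C to rt
Reagents that add atoms: none
Why: Copper-catalysed cross-coupling of a primary tosylate with a primary alkyl Grignard reagent forms the C9–C10 bond, with the free hydroxyl carried as its magnesium alkoxide at the cost of one equivalent of 12, as in couplings of 3-halo-2-methylpropanols.

**Step 7**
Reactants: 13
Product: 14 (2S)-2-methyl-3-{2-[(2R)-2-methyl-10-phenyldecyl]-1,3-dioxolan-2-yl}propanal
Conditions: TEMPO (10 mol %), PhI(OAc)2, CH2Cl2, rt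
Reagents that add atoms: none
Why: TEMPO/PhI(OAc)2 oxidises the primary alcohol to the aldehyde without over-oxidation or epimerisation of the α-methyl centre, and the ketal tolerates the weakly acidic medium.

**Step 8**
Reactants: 14
Product: 15 ethyl (4S)-4-methyl-5-{2-[(2R)-2-methyl-10-phenyldecyl]-1,3-dioxolan-2-yl}-3-oxopentanoate
Conditions: N2CHCO2Et, SnCl2 (10 mol %), CH2Cl2, rt
Reagents that add atoms: ethyl diazoacetate, CCOC(=O)C=[N+]=[N-]
Why: Roskamp homologation (SnCl2-catalysed addition of the diazo ester, 1,2-hydride shift and loss of N2) gives the β-keto ester directly under conditions that acetals and an α-stereocentre tolerate.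

**Step 9**
Reactants: 15
Product: 16 ethyl (3R,4S)-3-hydroxy-4-methyl-5-{2-[(2R)-2-methyl-10-phenyldecyl]-1,3-dioxolan-2-yl}pentanoate
Conditions: H2 (50 atm), RuCl2[(S)-BINAP](dmf)n (1 mol %), EtOH, 50 °C
Reagents that add atoms: none
Why: Noyori asymmetric hydrogenation of the β-keto ester is catalyst-controlled; (S)-BINAP delivers hydrogen in the spatial sense that turns methyl acetoacetate into the (S)-hydroxy ester, which is the (3R) carbinol here because the secondary alkyl C4 outranks CH2CO2Et, and the arene, ester and ketal are not reduced.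

**Step 10**
Reactants: 16
Product: 17 (3R,4S)-4-methyl-5-{2-[(2R)-2-methyl-10-phenyldecyl]-1,3-dioxolan-2-yl}pentane-1,3-diol
Conditions: LiBH4, THF, 0 °C to rt
Reagents that add atoms: none
Why: LiBH4 reduces the β-hydroxy ester to the primary alcohol and leaves the ketal untouched, giving the 1,3-diol.

**Step 11**
Reactants: 17
Product: 18 (3R,4S)-1-[(tert-butyldiphenylsilyl)oxy]-4-methyl-5-{2-[(2R)-2-methyl-10-phenyldecyl]-1,3-dioxolan-2-yl}pentan-3-ol
Conditions: TBDPSCl, imidazole, CH2Cl2, 0 °C
Reagents that add atoms: tert-butyl(chloro)diphenylsilane, CC(C)(C)[Si](Cl)(c1ccccc1)c1ccccc1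
Why: The bulky silyl chloride reacts selectively at the primary hydroxyl and leaves the hindered secondary C3–OH free for later activation.

**Step 12**
Reactants: 18
Product: 19 (3R,4S,8R)-1-[(tert-butyldiphenylsilyl)oxy]-3-hydroxy-4,8-dimethyl-16-phenylhexadecan-6-one
Conditions: PPTS, acetone/H2O, 55 °C
Reagents that add atoms: water, O
Why: Mild aqueous acid hydrolyses the dioxolane while the TBDPS ether survives, and with only one γ-hydroxyl present nothing beyond a reversible cyclic hemiketal can form.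

**Step 13**
Reactants: 19
Product: 20 (3R,4S,8R)-1-[(tert-butyldiphenylsilyl)oxy]-6-(methoxymethylidene)-4,8-dimethyl-16-phenylhexadecan-3-ol (E/Z mixture)
Conditions: MeOCH2PPh3Cl, KN(SiMe3)2 (excess), THF, 0 °C; then 19, 0 °C to rt; base-washed silica
Reagents that add atoms: (methoxymethyl)triphenylphosphonium chloride, COC[P+](c1ccccc1)(c1ccccc1)c1ccccc1.[Cl-]
Why: Wittig methoxymethylenation of the ketone (excess ylide, the hydroxyl riding as its alkoxide) gives the enol ether whose ozonolysis must place the carbonyl oxide on C6.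

**Step 14**
Reactants: 20
Product: 21 (3R,4S,8R)-1-[(tert-butyldiphenylsilyl)oxy]-6-(methoxymethylidene)-4,8-dimethyl-16-phenylhexadecan-3-yl methanesulfonate (E/Z mixture)
Conditions: MsCl, pyridine, CH2Cl2, 0 °C
Reagents that add atoms: methanesulfonyl chloride, CS(=O)(=O)Cl
Why: Sulfonylation under basic conditions, which the acid-sensitive enol ether tolerates, turns the C3 oxygen into a leaving group with retention at C3.

**Step 15**
Reactants: 21
Product: 23 tert-butyl{2-[(3S,4S)-6-methoxy-4-methyl-6-[(2R)-2-methyl-10-phenyldecyl]-1,2-dioxan-3-yl]ethoxy}diphenylsilane (both C6 epimers), via hydroperoxy ketal 22 (not isolated)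
Conditions: O3, CH2Cl2/MeOH (4:1), −78 °C; N2 purge, concentrate cold; then KOtBu, 18-crown-6, THF, 0 °C
Reagents that add atoms: ozone, [O-][O+]=O; methanol, CO
Why: Ozonolysis of the enol ether fragments the primary ozonide to methyl formate and the C6 carbonyl oxide, which methanol traps as hydroperoxy ketal 22 (Criegee/Griesbaum trapping), and the peroxide anion then displaces the C3 mesylate in a 6-exo-tet SN2 reaction with inversion, setting (3S) and closing the 1,2-dioxane as in known intramolecular alkylations of hydroperoxy acetals.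

**Step 16**
Reactants: 23
Product: 25 tert-butyl{2-[(3S,4S,6R)-4,6-dimethyl-6-[(2R)-2-methyl-10-phenyldecyl]-1,2-dioxan-3-yl]ethoxy}diphenylsilane, via peroxycarbenium ion 24 (not isolated)
Conditions: AlMe3 (3 equiv), TMSOTf (0.2 equiv), CH2Cl2, −78 °C
Reagents that add atoms: trimethylaluminium, C[Al](C)C
Why: Proposed new method: TMSOTf/AlMe3 ionises the C6 methoxy group of peroxyketal 23 to the cyclic peroxycarbenium ion 24, and methyl transfer from aluminium to C6 should outpace attack on peroxide oxygen at −78 °C; stereoelectronically preferred axial attack on the half-chair with the C4 methyl pseudoequatorial and the C3 side chain pseudoaxial on the opposite face places the new CH3 axial and trans to both, which is (6R), and both C6 epimers of 23 converge on the same cation; the closest known reactions are Lewis-acid substitutions of cyclic peroxyketals by allylsilanes and silyl ketene acetals through peroxycarbenium ions and the AlMe3 C-methylation of ketal-derived oxocarbenium ions, which the peroxide bridge of trioxane lactol derivatives survives.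

**Step 17**
Reactants: 25
Product: 26 2-[(3S,4S,6R)-4,6-dimethyl-6-[(2R)-2-methyl-10-phenyldecyl]-1,2-dioxan-3-yl]ethan-1-ol
Conditions: HF·pyridine, pyridine/THF, 0 °C to rt
Reagents that add atoms: none
Why: Buffered HF·pyridine cleaves the silyl ether without base and so avoids Kornblum–DeLaMare-type fragmentation at the C3–H of the dialkyl peroxide.

**Step 18**
Reactants: 26
Product: 27 2-[(3S,4S,6R)-4,6-dimethyl-6-[(2R)-2-methyl-10-phenyldecyl]-1,2-dioxan-3-yl]acetic acid (target)
Conditions: TEMPO (20 mol %), PhI(OAc)2 (2.2 equiv), MeCN/H2O (1:1), rt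
Reagents that add atoms: water, O
Why: TEMPO/PhI(OAc)2 in aqueous acetonitrile oxidises the primary alcohol through the aldehyde hydrate to the acid under near-neutral, non-reducing conditions that dialkyl peroxides tolerate and that should not promote β-elimination of the peroxide from the transient aldehyde.

**Compound list**
1 | 4-oxoheptanedioic acid | O=C(O)CCC(=O)CCC(=O)O | starting material
2 | (S)-4-benzyloxazolidin-2-one | O=C1N[C@@H](Cc2ccccc2)CO1 | starting material
3 | 4-oxoheptanedioic bis(pivalic) anhydride | CC(C)(C)C(=O)OC(=O)CCC(=O)CCC(=O)OC(=O)C(C)(C)C | intermediate (not isolated)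
4 | (4S,4'S)-3,3'-(4-oxoheptanedioyl)bis(4-benzyl-1,3-oxazolidin-2-one) | O=C(CCC(=O)CCC(=O)N1[C@@H](Cc2ccccc2)COC1=O)N1[C@@H](Cc2ccccc2)COC1=O | intermediate
5 | 4-oxoheptanedioyl bis[(S)-4-benzyloxazolidin-2-one] ethylene ketal | O=C(CCC1(CCC(=O)N2[C@@H](Cc3ccccc3)COC2=O)OCCO1)N1[C@@H](Cc2ccccc2)COC1=O | intermediate
6 | iodomethane | CI | starting material
7 | disodium bis-(Z)-enolate of 5 | [Na+].[Na+].[O-]/C(=C\CC1(C/C=C(\[O-])N2[C@@H](Cc3ccccc3)COC2=O)OCCO1)N1[C@@H](Cc2ccccc2)COC1=O | intermediate (not isolated)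
8 | (2S,6S)-2,6-dimethyl-4-oxoheptanedioyl bis[(S)-4-benzyloxazolidin-2-one] ethylene ketal | C[C@H](C(=O)N1[C@@H](Cc2ccccc2)COC1=O)CC1(OCCO1)C[C@H](C)C(=O)N1[C@@H](Cc2ccccc2)COC1=O | intermediate
9 | (2S,2'S)-3,3'-(1,3-dioxolane-2,2-diyl)bis(2-methylpropan-1-ol) | C[C@H](CO)CC1(OCCO1)C[C@H](C)CO | intermediate
10 | (2S)-3-{2-[(2S)-3-hydroxy-2-methylpropyl]-1,3-dioxolan-2-yl}-2-methylpropyl 4-methylbenzenesulfonate | C[C@H](COS(=O)(=O)c1ccc(C)cc1)CC1(OCCO1)C[C@H](C)CO | intermediate
11 | (7-bromoheptyl)benzene | BrCCCCCCCc1ccccc1 | starting material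
12 | 7-phenylheptylmagnesium bromide | Br[Mg]CCCCCCCc1ccccc1 | intermediate (not isolated)
13 | (2S)-2-methyl-3-{2-[(2R)-2-methyl-10-phenyldecyl]-1,3-dioxolan-2-yl}propan-1-ol | C[C@H](CCCCCCCCc1ccccc1)CC1(OCCO1)C[C@H](C)CO | intermediate
14 | (2S)-2-methyl-3-{2-[(2R)-2-methyl-10-phenyldecyl]-1,3-dioxolan-2-yl}propanal | C[C@H](CCCCCCCCc1ccccc1)CC1(OCCO1)C[C@H](C)C=O | intermediate
15 | ethyl (4S)-4-methyl-5-{2-[(2R)-2-methyl-10-phenyldecyl]-1,3-dioxolan-2-yl}-3-oxopentanoate | C[C@H](CCCCCCCCc1ccccc1)CC1(OCCO1)C[C@H](C)C(=O)CC(=O)OCC | intermediate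
16 | ethyl (3R,4S)-3-hydroxy-4-methyl-5-{2-[(2R)-2-methyl-10-phenyldecyl]-1,3-dioxolan-2-yl}pentanoate | C[C@H](CCCCCCCCc1ccccc1)CC1(OCCO1)C[C@H](C)[C@H](O)CC(=O)OCC | intermediate
17 | (3R,4S)-4-methyl-5-{2-[(2R)-2-methyl-10-phenyldecyl]-1,3-dioxolan-2-yl}pentane-1,3-diol | C[C@H](CCCCCCCCc1ccccc1)CC1(OCCO1)C[C@H](C)[C@H](O)CCO | intermediate
18 | (3R,4S)-1-[(tert-butyldiphenylsilyl)oxy]-4-methyl-5-{2-[(2R)-2-methyl-10-phenyldecyl]-1,3-dioxolan-2-yl}pentan-3-ol | C[C@H](CCCCCCCCc1ccccc1)CC1(OCCO1)C[C@H](C)[C@H](O)CCO[Si](c1ccccc1)(c1ccccc1)C(C)(C)C | intermediate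
19 | (3R,4S,8R)-1-[(tert-butyldiphenylsilyl)oxy]-3-hydroxy-4,8-dimethyl-16-phenylhexadecan-6-one (in equilibrium with its cyclic hemiketal) | C[C@H](CCCCCCCCc1ccccc1)CC(=O)C[C@H](C)[C@H](O)CCO[Si](c1ccccc1)(c1ccccc1)C(C)(C)C | intermediate
20 | (3R,4S,8R)-1-[(tert-butyldiphenylsilyl)oxy]-6-(methoxymethylidene)-4,8-dimethyl-16-phenylhexadecan-3-ol (E/Z mixture) | C[C@H](CCCCCCCCc1ccccc1)CC(=COC)C[C@H](C)[C@H](O)CCO[Si](c1ccccc1)(c1ccccc1)C(C)(C)C | intermediate
21 | methanesulfonate of 20 (E/Z mixture) | C[C@H](CCCCCCCCc1ccccc1)CC(=COC)C[C@H](C)[C@H](OS(C)(=O)=O)CCO[Si](c1ccccc1)(c1ccccc1)C(C)(C)C | intermediate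
22 | (3R,4S,8R)-1-[(tert-butyldiphenylsilyl)oxy]-6-hydroperoxy-6-methoxy-4,8-dimethyl-16-phenylhexadecan-3-yl methanesulfonate (C6 epimers) | C[C@H](CCCCCCCCc1ccccc1)CC(OC)(OO)C[C@H](C)[C@H](OS(C)(=O)=O)CCO[Si](c1ccccc1)(c1ccccc1)C(C)(C)C | intermediate (not isolated)
23 | tert-butyl{2-[(3S,4S)-6-methoxy-4-methyl-6-[(2R)-2-methyl-10-phenyldecyl]-1,2-dioxan-3-yl]ethoxy}diphenylsilane (C6 epimers) | C[C@H](CCCCCCCCc1ccccc1)CC1(OC)C[C@H](C)[C@H](CCO[Si](c2ccccc2)(c2ccccc2)C(C)(C)C)OO1 | intermediate
24 | (3S,4S)-1,2-dioxan-6-ylium (peroxycarbenium) ion derived from 23 | C[C@H](CCCCCCCCc1ccccc1)CC1C[C@H](C)[C@H](CCO[Si](c2ccccc2)(c2ccccc2)C(C)(C)C)O[O+]=1 | intermediate (not isolated)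
25 | tert-butyl{2-[(3S,4S,6R)-4,6-dimethyl-6-[(2R)-2-methyl-10-phenyldecyl]-1,2-dioxan-3-yl]ethoxy}diphenylsilane | C[C@H](CCCCCCCCc1ccccc1)C[C@]1(C)C[C@H](C)[C@H](CCO[Si](c2ccccc2)(c2ccccc2)C(C)(C)C)OO1 | intermediate
26 | 2-[(3S,4S,6R)-4,6-dimethyl-6-[(2R)-2-methyl-10-phenyldecyl]-1,2-dioxan-3-yl]ethan-1-ol | C[C@H](CCCCCCCCc1ccccc1)C[C@]1(C)C[C@H](C)[C@H](CCO)OO1 | intermediate
27 | 2-[(3S,4S,6R)-4,6-dimethyl-6-[(2R)-2-methyl-10-phenyldecyl]-1,2-dioxan-3-yl]acetic acid | C[C@H](CCCCCCCCc1ccccc1)C[C@]1(C)C[C@H](C)[C@H](CC(=O)O)OO1 | target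

**Totals**
Total step count: 18. Longest linear sequence: 18 steps (1 → 27); the Grignard reagent 12 is made within step 6.

**Steps most likely to fail**

1. Step 16 (C6 methylation). Methyl transfer to cation 24 may lose to O–O heterolysis (Criegee-type fragmentation), to proton loss from C5 or C7, or to reduction of the peroxide by the alane, and face selectivity may be incomplete. The fallback sets out from 19 and returns at 25; it builds C6 as a tertiary peroxide carbon that already carries its methyl, at the price of stereocontrol at C6. Ketone 19 would be methylenated (Ph3P=CH2, THF) to (3R,4S,8R)-1-[(tert-butyldiphenylsilyl)oxy]-4,8-dimethyl-6-methylidene-16-phenylhexadecan-3-ol F1 and mesylated (MsCl, pyridine) to its methanesulfonate F2. Mukaiyama–Isayama hydroperoxysilylation (Co(acac)2 cat., O2, Et3SiH, 1,2-dichloroethane) would give the tertiary triethylsilyl peroxide F3 as a C6 mixture. Bu4NF (THF, 0 °C) would free the peroxide anion, which closes on the C3 mesylate with inversion to give 25 together with its (6S) epimer F4, to be separated by chromatography.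

2. Step 15 (hydroperoxy ketal formation and ring closure). The carbonyl oxide may not be captured cleanly by methanol, or the peroxide anion may act as a base and eliminate the mesylate across C3–C4 in place of ring closure. The fallback sets out from 18 and returns at 23; it makes the C3–O bond first and intermolecularly and closes the ring by peroxyketalisation. Alcohol 18 would be mesylated (MsCl, pyridine) to (3R,4S)-1-[(tert-butyldiphenylsilyl)oxy]-4-methyl-5-{2-[(2R)-2-methyl-10-phenyldecyl]-1,3-dioxolan-2-yl}pentan-3-yl methanesulfonate F5. Displacement with 2-methoxyprop-2-yl hydroperoxide (CsOH·H2O, DMF) would give the inverted (3S) peroxyketal F6. TsOH in MeOH would then remove the 2-methoxypropan-2-yl group and the dioxolane, and the freed C3 hydroperoxide would close on C6 to give the cyclic methyl peroxyketal 23.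

3. Step 9 (asymmetric hydrogenation). The dioxolane may solvolyse in the weakly acidic hydrogenation medium, or catalyst control may be eroded by the adjacent C4 centre. The fallback sets out from 14 and returns at 17, with reagent-controlled allylation in place of the homologation/hydrogenation/reduction sequence. Aldehyde 14 would be treated with (+)-Ipc2B(allyl) (from (+)-Ipc2BOMe and allylMgBr; Et2O, −78 °C; NaOH/H2O2 work-up), the Brown reagent that adds to the Re face, to give (4R,5S)-5-methyl-6-{2-[(2R)-2-methyl-10-phenyldecyl]-1,3-dioxolan-2-yl}hex-1-en-4-ol F7. Ozonolysis with reductive work-up (O3, CH2Cl2/MeOH, −78 °C; then NaBH4) would give diol 17.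

**Further compounds**
F1 | step 16 | (3R,4S,8R)-1-[(tert-butyldiphenylsilyl)oxy]-4,8-dimethyl-6-methylidene-16-phenylhexadecan-3-ol | C[C@H](CCCCCCCCc1ccccc1)CC(=C)C[C@H](C)[C@H](O)CCO[Si](c1ccccc1)(c1ccccc1)C(C)(C)C
F2 | step 16 | (3R,4S,8R)-1-[(tert-butyldiphenylsilyl)oxy]-4,8-dimethyl-6-methylidene-16-phenylhexadecan-3-yl methanesulfonate | C[C@H](CCCCCCCCc1ccccc1)CC(=C)C[C@H](C)[C@H](OS(C)(=O)=O)CCO[Si](c1ccccc1)(c1ccccc1)C(C)(C)C
F3 | step 16 | (3R,4S,8R)-1-[(tert-butyldiphenylsilyl)oxy]-4,6,8-trimethyl-16-phenyl-6-[(triethylsilyl)peroxy]hexadecan-3-yl methanesulfonate (C6 epimers) | C[C@H](CCCCCCCCc1ccccc1)CC(C)(OO[Si](CC)(CC)CC)C[C@H](C)[C@H](OS(C)(=O)=O)CCO[Si](c1ccccc1)(c1ccccc1)C(C)(C)C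
F4 | step 16 | tert-butyl{2-[(3S,4S,6S)-4,6-dimethyl-6-[(2R)-2-methyl-10-phenyldecyl]-1,2-dioxan-3-yl]ethoxy}diphenylsilane (C6 epimer of 25) | C[C@H](CCCCCCCCc1ccccc1)C[C@@]1(C)C[C@H](C)[C@H](CCO[Si](c2ccccc2)(c2ccccc2)C(C)(C)C)OO1
F5 | step 15 | (3R,4S)-1-[(tert-butyldiphenylsilyl)oxy]-4-methyl-5-{2-[(2R)-2-methyl-10-phenyldecyl]-1,3-dioxolan-2-yl}pentan-3-yl methanesulfonate | C[C@H](CCCCCCCCc1ccccc1)CC1(OCCO1)C[C@H](C)[C@H](OS(C)(=O)=O)CCO[Si](c1ccccc1)(c1ccccc1)C(C)(C)C
F6 | step 15 | tert-butyl{[(3S,4S)-3-[(2-methoxypropan-2-yl)peroxy]-4-methyl-5-{2-[(2R)-2-methyl-10-phenyldecyl]-1,3-dioxolan-2-yl}pentyl]oxy}diphenylsilane | C[C@H](CCCCCCCCc1ccccc1)CC1(OCCO1)C[C@H](C)[C@@H](OOC(C)(C)OC)CCO[Si](c1ccccc1)(c1ccccc1)C(C)(C)C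
F7 | step 9 | (4R,5S)-5-methyl-6-{2-[(2R)-2-methyl-10-phenyldecyl]-1,3-dioxolan-2-yl}hex-1-en-4-ol | C[C@H](CCCCCCCCc1ccccc1)CC1(OCCO1)C[C@H](C)[C@H](O)CC=C
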